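The target is a trans-decalin (eudesmane numbering, see remark): ring A (C5–C10) and ring B (C1–C5, C10) share C5–C10. C10 lies between the oxygenated C1 and C9, so it is the carbon of a 2-methyl-1,3-diketone enolate; C4, carrying C15, lies between C3 and C5, a 2-alkylidenepropane-1,3-diyl unit. One palladium-catalysed double allylic alkylation of an acyclic precursor therefore joins C10 to C5 (ring A) and C2 to C3 (ring B), sets C5 and C10 from the C6/C7 stereocentres and leaves a C4=C15 methylene for dihydroxylation. The precursor is a 3,5-dioxo ester tethered to a bis(acetoxymethyl)alkene.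

Key step: step 10

Remark: eudesmane numbering is used throughout (C10 = methyl-bearing ring-fusion carbon, C5 = ring-fusion CH, C1 and C9 = the carbinol carbons on C10, C4 = quaternary carbon bearing O and the C15 CH2O, C6 = CH–O, C7 = CH–isopropyl). Compounds 1, 2, 4, 13, 14, 24 and 25 are assumed to be commercial.

Step 1
Reactants: 1 2-oxopropane-1,3-diyl diacetate (1,3-diacetoxyacetone); 2 2-(triphenylphosphoranylidene)acetaldehyde
Product: 3 2-(2-oxoethylidene)propane-1,3-diyl diacetate
Conditions: 1 (2 equiv), toluene, 80 °C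
Reagents that add atoms: none
Why: Wittig olefination of a ketone activated by two α-acyloxy groups with the stabilised formyl ylide; the ketone is symmetrical, so the trisubstituted enal has no E/Z issue, and excess ketone should limit a second olefination.

Step 2
Reactants: 4 (E)-4-methylpent-2-ene
Product: 6 (E)-4-methylpent-2-en-1-ylboronic acid pinacol ester, via allylpotassium 5 (not isolated)
Conditions: n-BuLi, KOt-Bu, THF, −78 to −50 °C; 2-isopropoxy-4,4,5,5-tetramethyl-1,3,2-dioxaborolane, −78 °C; HCl/Et2O
Reagents that add atoms: 2-isopropoxy-4,4,5,5-tetramethyl-1,3,2-dioxaborolane, CC(C)OB1OC(C)(C)C(C)(C)O1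
Why: Superbase metalation at the allylic methyl gives the (E)-allylpotassium, which should be borylated at its unhindered terminus with retention of E geometry, as in the standard preparation of (E)-crotylboronates.

Step 3
Reactants: 3; 6
Product: 8 2-[(2R,3R)-2-hydroxy-3-(propan-2-yl)pent-4-en-1-ylidene]propane-1,3-diyl diacetate, via pinacol borate ester 7 (not isolated)
Conditions: (R)-TRIP [(R)-3,3'-bis(2,4,6-triisopropylphenyl)-1,1'-binaphthyl-2,2'-diyl hydrogen phosphate] (5 mol %), toluene, 4 Å MS, −30 °C; aq. NaHCO3
Reagents that add atoms: none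
Why: Chiral phosphoric acid-catalysed allylboration through a closed chair transition state, in which the (E)-boronate places isopropyl equatorial to give the anti C6/C7 relationship and the catalyst enantiomer that directs attack to the Re face of the aldehyde sets (R)-C6.

Step 4
Reactants: 8
Product: 9 2-[(2R,3R)-2-[(tert-butyldimethylsilyl)oxy]-3-(propan-2-yl)pent-4-en-1-ylidene]propane-1,3-diyl diacetate
Conditions: TBSOTf, 2,6-lutidine, CH2Cl2, −78 °C
Reagents that add atoms: tert-butyldimethylsilyl triflate, CC(C)(C)[Si](C)(C)OS(=O)(=O)C(F)(F)F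
Why: Silylation of the hindered secondary allylic alcohol with the silyl triflate; unlike an ester, the silyl ether at this allylic position is not ionised by zerovalent palladium later.

Step 5
Reactants: 9
Product: 11 2-[(2R,3S)-2-[(tert-butyldimethylsilyl)oxy]-5-hydroxy-3-(propan-2-yl)pentylidene]propane-1,3-diyl diacetate, via B-alkyl-9-BBN adduct 10 (not isolated)
Conditions: 9-BBN, THF, 0 to 25 °C; aq. NaOAc, 30 % H2O2, 0 to 25 °C
Reagents that add atoms: hydrogen peroxide, OO
Why: Anti-Markovnikov hydroboration–oxidation; 9-BBN should react only with the monosubstituted alkene, the trisubstituted bis(acetoxymethyl) alkene being far slower, and the acetate-buffered oxidation spares the acetates.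

Step 6
Reactants: 11
Product: 12 2-[(2R,3S)-2-[(tert-butyldimethylsilyl)oxy]-5-oxo-3-(propan-2-yl)pentylidene]propane-1,3-diyl diacetate
Conditions: Dess–Martin periodinane, NaHCO3, CH2Cl2, 0 to 25 °C
Reagents that add atoms: none
Why: Dess–Martin oxidation of the primary alcohol to the aldehyde under buffered, non-basic conditions that leave acetates and silyl ether untouched.

Step 7
Reactants: 13 methyl 3-oxopentanoate; 14 2-(trimethylsilyl)ethanol
Product: 15 2-(trimethylsilyl)ethyl 3-oxopentanoate
Conditions: DMAP (10 mol %), toluene, 110 °C, removal of MeOH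
Reagents that add atoms: none
Why: Transesterification of a β-keto ester, giving a fluoride-cleavable ester so that the C2 activating group can later leave as CO2 under mild conditions.

Step 8
Reactants: 15; 12
Product: 17 2-(trimethylsilyl)ethyl (7S,8R)-11-acetoxy-10-(acetoxymethyl)-8-[(tert-butyldimethylsilyl)oxy]-5-hydroxy-4-methyl-3-oxo-7-(propan-2-yl)undec-9-enoate (C4/C5 epimer mixture), via keto ester dianion 16 (not isolated)
Conditions: 15 (1.3 equiv), NaH, THF, 0 °C; n-BuLi, 0 °C; 12, −78 °C; AcOH quench at −78 °C
Reagents that add atoms: none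
Why: Aldol addition of the β-keto ester dianion through its γ-carbon (future C10), which at −78 °C should be far faster than attack on the acetates; the two new centres form as mixtures and are both planarised later.

Step 9
Reactants: 17
Product: 18 2-(trimethylsilyl)ethyl (7S,8R)-11-acetoxy-10-(acetoxymethyl)-8-[(tert-butyldimethylsilyl)oxy]-4-methyl-3,5-dioxo-7-(propan-2-yl)undec-9-enoate
Conditions: Dess–Martin periodinane, NaHCO3, CH2Cl2, 0 to 25 °C
Reagents that add atoms: none
Why: Dess–Martin oxidation of the β-hydroxy ketone to the 2-methyl-1,3-diketone, giving the bis-pronucleophile with acidic C10–H and C2–H.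

Step 10
Reactants: 18
Product: 20 2-(trimethylsilyl)ethyl 6-[(tert-butyldimethylsilyl)oxy]-1,9-dioxoeudesm-4(15)-ene-2-carboxylate (trans-decalin; C5/C6/C7/C10 as in 28; C2 epimers), via ring-A monocycle 19 (not isolated)
Conditions: NaH (2.2 equiv), THF (0.01 M), 0 °C; Pd(PPh3)4 (10 mol %), 25 to 60 °C
Reagents that add atoms: none
Why: Zerovalent palladium ionises one allylic acetate to a π-allyl complex (C3–C4–C5), the C10 carbon of the chelated sodium diketone enolate attacks its internal terminus C5 (6-(enolendo)-exo-trig, ring A), and the catalyst then ionises the remaining allylic acetate of 19 so that the C2 keto ester enolate attacks a terminus of the second, symmetrical π-allyl (6-(enolendo)-endo-trig, ring B), leaving the C4=C15 methylene. The closest known reactions are the Tsuji–Trost allylation of β-dicarbonyl enolates and the palladium-catalysed [3+3] annulation of 3-oxoglutarate-type bis-nucleophiles with 2-methylenepropane-1,3-diyl diacetate, here run intramolecularly so that two rings form. C10 should be set by the Z (chelated) enolate geometry, which places the methyl axial and the C1 acyl group equatorial in the chair transition state; C5 should be set by the C6/C7 stereocentres, because an axial C6 silyloxy group would be syn-axial to that methyl, so silyloxy sits equatorial, isopropyl axial, and the allyl unit on C5 must be equatorial to avoid a syn-axial clash with isopropyl. This should give H5 trans to the methyl (trans-decalin) and trans to H6 as in the target, and since the palladium faces interconvert through the η1 form at the CH2 terminus the outcome is decided at C–C bond formation (Curtin–Hammett). The step needs C- over O-allylation and six- over eight-membered closure: acetate ionisation and O-allylation (allyl enol ethers) are reversible under the catalyst, and C10-to-C3 or C2-to-C5 closures would give eight-membered or larger rings. C2 forms as an epimer/enol mixture and is removed as a stereocentre in step 11.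

Step 11
Reactants: 20
Product: 22 (5R,6R,7S,10S)-6-hydroxyeudesm-4(15)-ene-1,9-dione, via β-keto acid 21 (not isolated)
Conditions: TBAF (4 equiv), AcOH (2 equiv), THF, 25 to 50 °C
Reagents that add atoms: none
Why: Fluoride cleaves the silyl ether and the 2-(trimethylsilyl)ethyl ester (loss of ethene) and the β-keto acid decarboxylates; acetic acid buffering should protect the non-enolisable 1,3-diketone from retro-Claisen cleavage.

Step 12
Reactants: 22
Product: 23 (4S,5R,6R,7S,10S)-4,6,15-trihydroxyeudesmane-1,9-dione
Conditions: OsO4 (2 mol %), NMO (1.5 equiv), acetone/H2O 4:1, 25 °C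
Reagents that add atoms: osmium tetroxide, O=[Os](=O)(=O)=O; N-methylmorpholine N-oxide, C[N+]1([O-])CCOCC1
Why: Upjohn dihydroxylation of the only alkene; osmium tetroxide should add to the exocyclic methylene from the equatorial face, anti to the syn-axial C10 methyl, giving the equatorial C4–OH and the axial C15 hydroxymethyl.

Step 13
Reactants: 24 iodobenzene; 25 3,3,3-triethoxyprop-1-ene (triethyl orthoacrylate)
Product: 26 (E)-(3,3,3-triethoxyprop-1-en-1-yl)benzene (triethyl orthocinnamate)
Conditions: Pd(OAc)2 (3 mol %), P(o-tol)3, Et3N, MeCN, 80 °C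
Reagents that add atoms: none
Why: Heck arylation of the monosubstituted alkene; the orthoester carbon carries no hydrogen, so β-hydride elimination can only give the (E)-styryl orthoester.

Step 14
Reactants: 23; 26
Product: 27 (4S,5R,6R,7S,10S)-1,9-dioxoeudesmane-4,6,15-triyl orthocinnamate
Conditions: 26 (1.5 equiv), CSA (10 mol %), benzene, 4 Å MS, 25 to 50 °C; Et3N quench
Reagents that add atoms: none
Why: Acid-catalysed transorthoesterification in which the primary C15–OH, the equatorial tertiary C4–OH and the peri equatorial C6–OH replace the three ethoxy groups to give the 2,7,8-trioxabicyclo[3.2.1]octane cage under thermodynamic control, the cage fixing the configuration of the orthoester carbon.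

Step 15
Reactants: 27
Product: 28 (1S,4S,5R,6R,7S,9R,10S)-1,9-dihydroxyeudesmane-4,6,15-triyl orthocinnamate (CNP0252898.2)
Conditions: NaBH4 (4 equiv), THF/MeOH 4:1, −20 to 0 °C
Reagents that add atoms: none
Why: Borohydride reduction of both ketones by axial attack on the face anti to the axial C10 methyl, which hinders the equatorial trajectory at C1 and C9, should give both equatorial alcohols cis to the methyl (syn-1,3-diol); the cage orthoester and the styryl alkene are inert to NaBH4.

Compound list
1 | 2-oxopropane-1,3-diyl diacetate | CC(=O)OCC(=O)COC(C)=O | starting material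
2 | 2-(triphenylphosphoranylidene)acetaldehyde | O=CC=P(c1ccccc1)(c1ccccc1)c1ccccc1 | starting material
3 | 2-(2-oxoethylidene)propane-1,3-diyl diacetate | CC(=O)OCC(COC(C)=O)=CC=O | intermediate
4 | (E)-4-methylpent-2-ene | C/C=C/C(C)C | starting material
5 | (E)-4-methylpent-2-en-1-ylpotassium | [K]C/C=C/C(C)C | intermediate (not isolated)
6 | 4,4,5,5-tetramethyl-2-[(E)-4-methylpent-2-en-1-yl]-1,3,2-dioxaborolane | CC(C)/C=C/CB1OC(C)(C)C(C)(C)O1 | intermediate
7 | pinacol borate ester of 8 | CC(C)[C@H](C=C)[C@@H](OB1OC(C)(C)C(C)(C)O1)C=C(COC(C)=O)COC(C)=O | intermediate (not isolated)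
8 | 2-[(2R,3R)-2-hydroxy-3-(propan-2-yl)pent-4-en-1-ylidene]propane-1,3-diyl diacetate | CC(C)[C@H](C=C)[C@@H](O)C=C(COC(C)=O)COC(C)=O | intermediate
9 | 2-[(2R,3R)-2-[(tert-butyldimethylsilyl)oxy]-3-(propan-2-yl)pent-4-en-1-ylidene]propane-1,3-diyl diacetate | CC(C)[C@H](C=C)[C@@H](O[Si](C)(C)C(C)(C)C)C=C(COC(C)=O)COC(C)=O | intermediate
10 | B-alkyl-9-borabicyclo[3.3.1]nonane adduct of 9 (boron on the terminal carbon) | CC(C)[C@H](CCB1C2CCCC1CCC2)[C@@H](O[Si](C)(C)C(C)(C)C)C=C(COC(C)=O)COC(C)=O | intermediate (not isolated)
11 | 2-[(2R,3S)-2-[(tert-butyldimethylsilyl)oxy]-5-hydroxy-3-(propan-2-yl)pentylidene]propane-1,3-diyl diacetate | CC(C)[C@H](CCO)[C@@H](O[Si](C)(C)C(C)(C)C)C=C(COC(C)=O)COC(C)=O | intermediate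
12 | 2-[(2R,3S)-2-[(tert-butyldimethylsilyl)oxy]-5-oxo-3-(propan-2-yl)pentylidene]propane-1,3-diyl diacetate | CC(C)[C@H](CC=O)[C@@H](O[Si](C)(C)C(C)(C)C)C=C(COC(C)=O)COC(C)=O | intermediate
13 | methyl 3-oxopentanoate | CCC(=O)CC(=O)OC | starting material
14 | 2-(trimethylsilyl)ethanol | C[Si](C)(C)CCO | starting material
15 | 2-(trimethylsilyl)ethyl 3-oxopentanoate | CCC(=O)CC(=O)OCC[Si](C)(C)C | intermediate
16 | sodium lithium dianion (bis-enolate) of 15 | CC=C([O-])C=C([O-])OCC[Si](C)(C)C.[Na+].[Li+] | intermediate (not isolated)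
17 | 2-(trimethylsilyl)ethyl (7S,8R)-11-acetoxy-10-(acetoxymethyl)-8-[(tert-butyldimethylsilyl)oxy]-5-hydroxy-4-methyl-3-oxo-7-(propan-2-yl)undec-9-enoate, C4/C5 epimers | CC(C)[C@H](CC(O)C(C)C(=O)CC(=O)OCC[Si](C)(C)C)[C@@H](O[Si](C)(C)C(C)(C)C)C=C(COC(C)=O)COC(C)=O | intermediate
18 | 2-(trimethylsilyl)ethyl (7S,8R)-11-acetoxy-10-(acetoxymethyl)-8-[(tert-butyldimethylsilyl)oxy]-4-methyl-3,5-dioxo-7-(propan-2-yl)undec-9-enoate | CC(C)[C@H](CC(=O)C(C)C(=O)CC(=O)OCC[Si](C)(C)C)[C@@H](O[Si](C)(C)C(C)(C)C)C=C(COC(C)=O)COC(C)=O | intermediate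
19 | ring-A monocycle: 2-(trimethylsilyl)ethyl 3-oxo-3-{2-(3-acetoxyprop-1-en-2-yl)-3-[(tert-butyldimethylsilyl)oxy]-1-methyl-6-oxo-4-(propan-2-yl)cyclohexyl}propanoate, ring centres as in 20 | CC(C)[C@@H]1CC(=O)[C@@](C(=O)CC(=O)OCC[Si](C)(C)C)(C)[C@H]([C@@H]1O[Si](C)(C)C(C)(C)C)C(=C)COC(C)=O | intermediate (not isolated)
20 | 2-(trimethylsilyl)ethyl 6-[(tert-butyldimethylsilyl)oxy]-1,9-dioxoeudesm-4(15)-ene-2-carboxylate, trans-fused, C5/C6/C7/C10 as in 28, C2 unspecified | CC(C)[C@@H]1CC(=O)[C@@]2(C)[C@H]([C@@H]1O[Si](C)(C)C(C)(C)C)C(=C)CC(C(=O)OCC[Si](C)(C)C)C2=O | intermediate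
21 | 6-hydroxy-1,9-dioxoeudesm-4(15)-ene-2-carboxylic acid, ring centres as in 22 | CC(C)[C@@H]1CC(=O)[C@@]2(C)[C@H]([C@@H]1O)C(=C)CC(C(=O)O)C2=O | intermediate (not isolated)
22 | (5R,6R,7S,10S)-6-hydroxyeudesm-4(15)-ene-1,9-dione | CC(C)[C@@H]1CC(=O)[C@@]2(C)[C@H]([C@@H]1O)C(=C)CCC2=O | intermediate
23 | (4S,5R,6R,7S,10S)-4,6,15-trihydroxyeudesmane-1,9-dione | CC(C)[C@@H]1CC(=O)[C@@]2(C)[C@H]([C@@H]1O)[C@](O)(CO)CCC2=O | intermediate
24 | iodobenzene | Ic1ccccc1 | starting material
25 | 3,3,3-triethoxyprop-1-ene | C=CC(OCC)(OCC)OCC | starting material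
26 | (E)-(3,3,3-triethoxyprop-1-en-1-yl)benzene | CCOC(OCC)(OCC)/C=C/c1ccccc1 | intermediate
27 | (4S,5R,6R,7S,10S)-1,9-dioxoeudesmane-4,6,15-triyl orthocinnamate | CC(C)[C@@H]1CC(=O)[C@@]2(C)[C@@H]3[C@@H]1O[C@]1(/C=C/c4ccccc4)OC[C@@]3(CCC2=O)O1 | intermediate
28 | (1S,4S,5R,6R,7S,9R,10S)-1,9-dihydroxyeudesmane-4,6,15-triyl orthocinnamate; trans-decalin, C10 methyl axial, 1-OH and 9-OH equatorial and cis to it, 7-isopropyl axial and trans to it | CC(C)[C@@H]1C[C@@H](O)[C@@]2(C)[C@@H]3[C@@H]1O[C@]1(/C=C/c4ccccc4)OC[C@@]3(CC[C@@H]2O)O1 | target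

Total step count: 15. Longest linear sequence: 12 steps (1, 3, 4, 5, 6, 8, 9, 10, 11, 12, 14, 15).

Steps most likely to fail

Step 10. C–C bond formation at the hindered, oxygen-flanked C5 terminus may be slow, so that O-allylation, β-hydride loss to a diene or intermolecular allylation compete, or the second ionisation may not follow in the same flask. The fallback builds the rings one at a time and closes ring B by SN2 alkylation instead of a second π-allyl trapping. Starting from 18, the first allylation is run alone with one equivalent of NaH and Pd(PPh3)4 at 25 °C, and the ring-A monocycle 19 is isolated and purified. Its remaining primary acetate is removed with Candida antarctica lipase B in pH 7 buffer to give the allylic alcohol F1. CBr4/PPh3 converts this into the allylic bromide F2, and Cs2CO3 in DMF closes ring B by C-alkylation of the keto ester, returning to the route at 20.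

Step 15. Hydride may reach C9 along the equatorial trajectory because the axial C7 isopropyl group shields the axial one, which would give the axial 9-epimer. The fallback reduces under thermodynamic control before the styryl group is present. From 23, NaBH4 (1 equiv, MeOH, −40 °C) reduces the unhindered C1 ketone to the hydroxy ketone F3. Li in NH3/THF with t-BuOH at −78 °C then reduces C9 to the more stable equatorial alcohol, giving the pentaol F4. Exchange with 26 (1.05 equiv, CSA) forms the cage on the 4,6,15-triol and returns to the route at 28.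

Step 1. Addition of the stabilised ylide to the ketone may be sluggish, and the product enal may be olefinated again to a dienal. The fallback replaces olefination by alkynylation and Meyer–Schuster rearrangement. From 1, HC≡CMgBr (THF, −78 °C) adds to the activated ketone faster than to the acetates and gives the propargylic alcohol F5. Ph3PAuNTf2 (2 mol %, toluene, 1 equiv MeOH, 25 °C) rearranges it to the enal, returning to the route at 3.

Further compounds
F1 | step 10 | allylic alcohol from 19 (acetate replaced by OH) | CC(C)[C@@H]1CC(=O)[C@@](C(=O)CC(=O)OCC[Si](C)(C)C)(C)[C@H]([C@@H]1O[Si](C)(C)C(C)(C)C)C(=C)CO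
F2 | step 10 | allylic bromide from F1 | CC(C)[C@@H]1CC(=O)[C@@](C(=O)CC(=O)OCC[Si](C)(C)C)(C)[C@H]([C@@H]1O[Si](C)(C)C(C)(C)C)C(=C)CBr
F3 | step 15 | (1S,4S,5R,6R,7S,10S)-1,4,6,15-tetrahydroxyeudesman-9-one | CC(C)[C@@H]1CC(=O)[C@@]2(C)[C@H]([C@@H]1O)[C@](O)(CO)CC[C@@H]2O
F4 | step 15 | (1S,4S,5R,6R,7S,9R,10S)-eudesmane-1,4,6,9,15-pentol | CC(C)[C@@H]1C[C@@H](O)[C@@]2(C)[C@H]([C@@H]1O)[C@](O)(CO)CC[C@@H]2O
F5 | step 1 | 2-ethynyl-2-hydroxypropane-1,3-diyl diacetate | CC(=O)OCC(O)(C#C)COC(C)=O
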